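Everything rests on the C12'–C13' single bond, which links the E-disubstituted alkene C11'=C12' to the methyl-bearing alkene C13'=C14'. The central triene C13–C13' is locally C2-symmetric, so C12–C13 and C12'–C13' are twin bonds: a symmetric (2E,4E,6E)-2,7-dibromoocta-2,4,6-triene is coupled first with the β-ring C16 enyne and then, in the key step, with the ε-ring C16 enyne. There, hydrozirconation turns the terminal alkyne C11'≡C12' into an E-alkenyl nucleophile that palladium joins to the C13' bromide of the β-ring C24 polyene, creating the bond and the C11'=C12' geometry in one operation. Desilylation and double Steglich acylation of lutein with α-linolenic acid finish the route.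

Key step: step 15

Assumption: (4R,6R)-actinol (1) and (R)-α-ionone (17) are taken as purchasable enantiopure chiral-pool materials; positions are given in carotenoid numbering (β-ring C1–C6, chain C7–C15 and C15'–C7', ε-ring C1'–C6'), and all polyenes are handled under argon in the dark.

Step 1
Reactants: 1 (4R,6R)-actinol
Product: 2 (4R,6R)-4-(tert-butyldimethylsilyloxy)-2,2,6-trimethylcyclohexan-1-one
Conditions: TBSCl, imidazole, DMF, rt
Reagents that add atoms: tert-butyldimethylsilyl chloride CC(C)(C)[Si](C)(C)Cl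
Why: Silyl ether formation masks the secondary hydroxyl before enolate chemistry and touches no stereocentre.

Step 2
Reactants: 2 (4R,6R)-4-(tert-butyldimethylsilyloxy)-2,2,6-trimethylcyclohexan-1-one
Product: 4 (R)-4-(tert-butyldimethylsilyloxy)-2,6,6-trimethylcyclohex-1-en-1-yl trifluoromethanesulfonate, via lithium enolate 3 (not isolated)
Conditions: LiN(i-Pr)2, THF, −78 °C; then PhNTf2, −78 °C to rt
Reagents that add atoms: N-phenylbis(trifluoromethanesulfonimide) O=S(=O)(N(c1ccccc1)S(=O)(=O)C(F)(F)F)C(F)(F)F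
Why: Only C6 of the ketone carries an α-hydrogen, so a single enolate forms and is trapped on oxygen (enol triflate formation); the C6 stereocentre is erased on purpose and the carbinol carbon, the later C3 of the target, stays R.

Step 3
Reactants: 5 (E)-3-methylpent-2-en-4-yn-1-ol
Product: 6 (2E,4E)-3-methyl-5-(tributylstannyl)penta-2,4-dien-1-ol
Conditions: Bu3SnH, PdCl2(PPh3)2 (cat.), THF, 0 °C to rt
Reagents that add atoms: tributyltin hydride CCCC[SnH](CCCC)CCCC
Why: Palladium-catalysed syn hydrostannation of the terminal alkyne should place tin on the terminal carbon and give the E-alkenylstannane, leaving the existing E-trisubstituted alkene untouched.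

Step 4
Reactants: 4 (R)-4-(tert-butyldimethylsilyloxy)-2,6,6-trimethylcyclohex-1-en-1-yl trifluoromethanesulfonate; 6 (2E,4E)-3-methyl-5-(tributylstannyl)penta-2,4-dien-1-ol
Product: 7 β-ring C15 alcohol (2E,4E)-5-[(R)-4-(tert-butyldimethylsilyloxy)-2,6,6-trimethylcyclohex-1-en-1-yl]-3-methylpenta-2,4-dien-1-ol
Conditions: Pd2(dba)3 (cat.), AsPh3, NMP, 50 °C
Reagents that add atoms: none
Why: Stille coupling of the hindered cyclohexenyl triflate with the alkenylstannane should form the C6–C7 bond with retention of both alkene geometries, the soft AsPh3 ligand speeding the transmetalation.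

Step 5
Reactants: 7 β-ring C15 alcohol
Product: 8 β-ring C15 aldehyde (2E,4E)-5-[(R)-4-(tert-butyldimethylsilyloxy)-2,6,6-trimethylcyclohex-1-en-1-yl]-3-methylpenta-2,4-dienal
Conditions: MnO2, CH2Cl2, rt
Reagents that add atoms: none
Why: MnO2 oxidises the allylic primary alcohol selectively to the dienal (allylic alcohol oxidation) without touching the silyl ether or the alkene geometry.

Step 6
Reactants: 8 β-ring C15 aldehyde
Product: 9 β-ring C16 enyne tert-butyldimethyl{[(R)-3,5,5-trimethyl-4-((1E,3E)-3-methylhexa-1,3-dien-5-yn-1-yl)cyclohex-3-en-1-yl]oxy}silane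
Conditions: TMSCHN2, LiN(i-Pr)2, THF, −78 °C to rt
Reagents that add atoms: (trimethylsilyl)diazomethane C[Si](C)(C)C=[N+]=[N-]
Why: Colvin homologation: the lithiated silyldiazomethane adds 1,2 to the enal and, after Peterson-type elimination, loss of nitrogen and a 1,2-hydrogen shift, should deliver the terminal alkyne with one added carbon (C12) and unchanged diene geometry.

Step 7
Reactants: 10 propyne
Product: 11 (E)-2-bromo-1-iodoprop-1-ene
Conditions: IBr, CH2Cl2, −78 to 0 °C, dark
Reagents that add atoms: iodine monobromide IBr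
Why: Electrophilic anti addition of IBr to the alkyne should put iodine on the terminal carbon and bromide on the methyl-bearing carbon (Markovnikov), giving the E-dihalide.

Step 8
Reactants: 11 (E)-2-bromo-1-iodoprop-1-ene (2.1 equiv); 12 (E)-1,2-bis(tributylstannyl)ethene
Product: 14 (2E,4E,6E)-2,7-dibromoocta-2,4,6-triene, via bromodienylstannane 13 (not isolated)
Conditions: PdCl2(MeCN)2 (cat.), DMF, rt, dark
Reagents that add atoms: none
Why: Twofold Stille coupling: oxidative addition into C–I is far faster than into C–Br, so each tin terminus should be alkenylated at the iodide with retention while both bromides survive as the handles of the C8 linchpin.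

Step 9
Reactants: 9 β-ring C16 enyne; 14 (2E,4E,6E)-2,7-dibromoocta-2,4,6-triene (3 equiv)
Product: 16 β-ring C24 bromide tert-butyl{[(R)-4-((1E,3E,5E,7E,9E,11E)-12-bromo-3,7-dimethyltrideca-1,3,5,7,9,11-hexaen-1-yl)-3,5,5-trimethylcyclohex-3-en-1-yl]oxy}dimethylsilane, via β-ring dienylzirconocene 15 (not isolated)
Conditions: Cp2Zr(H)Cl (1.1 equiv), THF, rt; then 14, Pd(PPh3)4 (cat.), ZnCl2 (cat.), THF, rt to 40 °C, dark
Reagents that add atoms: none
Why: Syn hydrozirconation of the terminal alkyne gives the E-dienylzirconocene with zirconium on C12, which should couple with one C–Br bond of the linchpin under palladium and zinc cocatalysis (Negishi alkenyl–alkenyl coupling) to form C12–C13 with retention, the recoverable excess of 14 holding the reaction at the mono stage.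

Step 10
Reactants: 17 (R)-α-ionone
Product: 18 ε-ring C15 nitrile (2E,4E)-3-methyl-5-[(1R)-2,6,6-trimethylcyclohex-2-en-1-yl]penta-2,4-dienenitrile
Conditions: (EtO)2P(O)CH2CN, NaH, THF, 0 °C to rt
Reagents that add atoms: diethyl cyanomethylphosphonate CCOP(=O)(CC#N)OCC
Why: Horner–Wadsworth–Emmons olefination of the methyl ketone with the stabilised, weakly basic phosphonate anion should give mainly the 9'E dienenitrile (the minor 9'Z isomer is removed by chromatography) without disturbing the C6' stereocentre.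

Step 11
Reactants: 18 ε-ring C15 nitrile
Product: 19 (2E,4E)-3-methyl-5-[(1R)-2,6,6-trimethyl-4-oxocyclohex-2-en-1-yl]penta-2,4-dienenitrile
Conditions: t-BuOOH (70% in water), Rh2(cap)4 (dirhodium tetrakis(caprolactamate), cat.), 1,2-dichloroethane, 40 °C
Reagents that add atoms: tert-butyl hydroperoxide CC(C)(C)OO
Why: Radical allylic oxidation by tert-butylperoxyl radicals should convert the only secondary allylic methylene (C3') into the enone carbonyl, the electron-poor dienenitrile and the hindered C6'–H being left alone.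

Step 12
Reactants: 19 (2E,4E)-3-methyl-5-[(1R)-2,6,6-trimethyl-4-oxocyclohex-2-en-1-yl]penta-2,4-dienenitrile
Product: 20 (2E,4E)-5-[(1R,4R)-4-hydroxy-2,6,6-trimethylcyclohex-2-en-1-yl]-3-methylpenta-2,4-dienenitrile
Conditions: (S)-2-methyl-CBS-oxazaborolidine (cat.), catecholborane, toluene, −78 °C
Reagents that add atoms: none
Why: Corey–Bakshi–Shibata reduction: the (S)-oxazaborolidine–borane complex should deliver hydride to the enone face that gives the R carbinol (alkenyl side as the large group), setting C3' by reagent control, and the substrate should reinforce this because attack anti to the pseudoaxial C1' methyl also leads to the alcohol trans to the C6' side chain.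

Step 13
Reactants: 20 (2E,4E)-5-[(1R,4R)-4-hydroxy-2,6,6-trimethylcyclohex-2-en-1-yl]-3-methylpenta-2,4-dienenitrile
Product: 22 ε-ring C15 hydroxy aldehyde (2E,4E)-5-[(1R,4R)-4-hydroxy-2,6,6-trimethylcyclohex-2-en-1-yl]-3-methylpenta-2,4-dienal, via N-aluminio aldimine 21 (not isolated)
Conditions: i-Bu2AlH (3 equiv), CH2Cl2, −78 to −40 °C; then aqueous potassium sodium tartrate, wet silica gel, 0 °C
Reagents that add atoms: water O
Why: Partial reduction of the nitrile stops at the N-aluminio aldimine (the hydroxyl riding along as its aluminium alkoxide), and mild hydrolysis should release the dienal without ionising the allylic alcohol (nitrile to aldehyde reduction).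

Step 14
Reactants: 22 ε-ring C15 hydroxy aldehyde
Product: 23 ε-ring C16 enyne (1R,4R)-3,5,5-trimethyl-4-[(1E,3E)-3-methylhexa-1,3-dien-5-yn-1-yl]cyclohex-2-en-1-ol
Conditions: TMSCHN2, LiN(i-Pr)2 (2.2 equiv), THF, −78 °C to rt
Reagents that add atoms: (trimethylsilyl)diazomethane C[Si](C)(C)C=[N+]=[N-]
Why: Colvin homologation as in step 6, with a second equivalent of base carrying the hydroxyl as its lithium alkoxide, should convert the dienal into the terminal enyne and add C12'.

Step 15
Reactants: 23 ε-ring C16 enyne; 16 β-ring C24 bromide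
Product: 25 (3R,3'R,6'R)-lutein 3-O-tert-butyldimethylsilyl ether, via ε-ring dienylzirconocene 24 (not isolated)
Conditions: Cp2Zr(H)Cl (2.2 equiv), THF, rt; then 16, Pd(PPh3)4 (cat.), ZnCl2 (cat.), THF, rt to 40 °C, dark
Reagents that add atoms: none
Why: Cp2Zr(H)Cl first turns the 3'-hydroxyl into an inert zirconium alkoxide and then adds syn across the terminal alkyne C11'≡C12' with zirconium on C12', so the E-dienylzirconocene 24 should form with regio- and stereocontrol dictated by the terminal position of the alkyne. Zerovalent palladium inserts into the C13'–Br bond of 16 with retention, ZnCl2 shuttles the alkenyl group from zirconium to palladium, and reductive elimination forms the C12'–C13' bond. The closest known reaction type is the one-pot hydrozirconation/Negishi alkenyl–alkenyl coupling used for conjugated polyenes. No ring is closed and no stereocentre is formed; the step fixes the E geometry of C11'=C12' through the syn addition and keeps the E geometry of C13'=C14' through retention at the bromide carbon. The selectivity needed is hydrozirconation of the alkyne in preference to the di- and trisubstituted alkenes of the ε-ring and chain, secured by the far higher reactivity of a terminal alkyne towards the zirconium hydride at room temperature, and all hydride is consumed before 16 is added. Heat and light are kept low so that the nonaene should not isomerise.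

Step 16
Reactants: 25 (3R,3'R,6'R)-lutein 3-O-tert-butyldimethylsilyl ether
Product: 26 (3R,3'R,6'R)-lutein
Conditions: Bu4NF, THF, 0 °C to rt, dark
Reagents that add atoms: none
Why: Fluoride cleaves the Si–O bond (desilylation) under non-acidic conditions that should spare the ionisable allylic 3'-alcohol and the polyene.

Step 17
Reactants: 26 (3R,3'R,6'R)-lutein; 27 α-linolenic acid (2.5 equiv)
Product: 31 (3R,3'R,6'R)-lutein di-α-linolenate (target), via O-acylisourea 28 (not isolated), via lutein 3-monolinolenate 29 (not isolated), via lutein 3'-monolinolenate 30 (not isolated)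
Conditions: DCC, DMAP (cat.), CH2Cl2, 0 °C to rt, argon, dark
Reagents that add atoms: none
Why: Steglich esterification: DCC activates the acid as the O-acylisourea and DMAP relays the acyl group to both secondary hydroxyls under neutral conditions, with retention at C3 and C3' and without touching the skipped Z-triene of the acid.

Compound list
1 | (4R,6R)-actinol, (4R,6R)-4-hydroxy-2,2,6-trimethylcyclohexan-1-one | O[C@@H]1C[C@@H](C)C(=O)C(C)(C)C1 | starting material
2 | (4R,6R)-4-(tert-butyldimethylsilyloxy)-2,2,6-trimethylcyclohexan-1-one | CC(C)(C)[Si](C)(C)O[C@@H]1C[C@@H](C)C(=O)C(C)(C)C1 | intermediate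
3 | lithium enolate of 2, lithium (R)-4-(tert-butyldimethylsilyloxy)-2,6,6-trimethylcyclohex-1-en-1-olate (formed in the flask) | CC(C)(C)[Si](C)(C)O[C@@H]1CC(C)=C(O[Li])C(C)(C)C1 | intermediate
4 | (R)-4-(tert-butyldimethylsilyloxy)-2,6,6-trimethylcyclohex-1-en-1-yl trifluoromethanesulfonate | CC(C)(C)[Si](C)(C)O[C@@H]1CC(C)=C(OS(=O)(=O)C(F)(F)F)C(C)(C)C1 | intermediate
5 | (E)-3-methylpent-2-en-4-yn-1-ol | C#C/C(C)=C/CO | starting material
6 | (2E,4E)-3-methyl-5-(tributylstannyl)penta-2,4-dien-1-ol | CCCC[Sn](CCCC)(CCCC)/C=C/C(C)=C/CO | intermediate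
7 | β-ring C15 alcohol, (2E,4E)-5-[(R)-4-(tert-butyldimethylsilyloxy)-2,6,6-trimethylcyclohex-1-en-1-yl]-3-methylpenta-2,4-dien-1-ol | CC(C)(C)[Si](C)(C)O[C@@H]1CC(C)=C(/C=C/C(C)=C/CO)C(C)(C)C1 | intermediate
8 | β-ring C15 aldehyde, (2E,4E)-5-[(R)-4-(tert-butyldimethylsilyloxy)-2,6,6-trimethylcyclohex-1-en-1-yl]-3-methylpenta-2,4-dienal | CC(C)(C)[Si](C)(C)O[C@@H]1CC(C)=C(/C=C/C(C)=C/C=O)C(C)(C)C1 | intermediate
9 | β-ring C16 enyne, tert-butyldimethyl{[(R)-3,5,5-trimethyl-4-((1E,3E)-3-methylhexa-1,3-dien-5-yn-1-yl)cyclohex-3-en-1-yl]oxy}silane | CC(C)(C)[Si](C)(C)O[C@@H]1CC(C)=C(/C=C/C(C)=C/C#C)C(C)(C)C1 | intermediate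
10 | propyne | CC#C | starting material
11 | (E)-2-bromo-1-iodoprop-1-ene | Br/C(C)=C/I | intermediate
12 | (E)-1,2-bis(tributylstannyl)ethene | CCCC[Sn](CCCC)(CCCC)/C=C/[Sn](CCCC)(CCCC)CCCC | starting material
13 | tributyl[(1E,3E)-4-bromopenta-1,3-dien-1-yl]stannane (formed in the flask) | CCCC[Sn](CCCC)(CCCC)/C=C/C=C(C)/Br | intermediate
14 | (2E,4E,6E)-2,7-dibromoocta-2,4,6-triene | Br/C(C)=C/C=C/C=C(C)/Br | intermediate
15 | β-ring E-dienylzirconocene chloride from 9, chlorobis(cyclopentadienyl)zirconium on C12 (formed in the flask; cyclopentadienyl rings drawn σ-bonded) | CC(C)(C)[Si](C)(C)O[C@@H]1CC(C)=C(/C=C/C(C)=C/C=C/[Zr](Cl)(C2C=CC=C2)C2C=CC=C2)C(C)(C)C1 | intermediate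
16 | β-ring C24 bromide, tert-butyl{[(R)-4-((1E,3E,5E,7E,9E,11E)-12-bromo-3,7-dimethyltrideca-1,3,5,7,9,11-hexaen-1-yl)-3,5,5-trimethylcyclohex-3-en-1-yl]oxy}dimethylsilane (bromine on C13') | CC(C)(C)[Si](C)(C)O[C@@H]1CC(C)=C(/C=C/C(C)=C/C=C/C(C)=C/C=C/C=C(C)/Br)C(C)(C)C1 | intermediate
17 | (R)-α-ionone, (3E)-4-[(1R)-2,6,6-trimethylcyclohex-2-en-1-yl]but-3-en-2-one | CC(=O)/C=C/[C@H]1C(C)=CCCC1(C)C | starting material
18 | ε-ring C15 nitrile, (2E,4E)-3-methyl-5-[(1R)-2,6,6-trimethylcyclohex-2-en-1-yl]penta-2,4-dienenitrile | N#C/C=C(C)/C=C/[C@H]1C(C)=CCCC1(C)C | intermediate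
19 | (2E,4E)-3-methyl-5-[(1R)-2,6,6-trimethyl-4-oxocyclohex-2-en-1-yl]penta-2,4-dienenitrile | N#C/C=C(C)/C=C/[C@H]1C(C)=CC(=O)CC1(C)C | intermediate
20 | (2E,4E)-5-[(1R,4R)-4-hydroxy-2,6,6-trimethylcyclohex-2-en-1-yl]-3-methylpenta-2,4-dienenitrile | N#C/C=C(C)/C=C/[C@H]1C(C)=C[C@H](O)CC1(C)C | intermediate
21 | N-(diisobutylaluminio) aldimine of 22 with the hydroxyl as diisobutylaluminium alkoxide (formed in the flask) | CC(C)C[Al](CC(C)C)N=C/C=C(C)/C=C/[C@H]1C(C)=C[C@H](O[Al](CC(C)C)CC(C)C)CC1(C)C | intermediate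
22 | ε-ring C15 hydroxy aldehyde, (2E,4E)-5-[(1R,4R)-4-hydroxy-2,6,6-trimethylcyclohex-2-en-1-yl]-3-methylpenta-2,4-dienal | O=C/C=C(C)/C=C/[C@H]1C(C)=C[C@H](O)CC1(C)C | intermediate
23 | ε-ring C16 enyne, (1R,4R)-3,5,5-trimethyl-4-[(1E,3E)-3-methylhexa-1,3-dien-5-yn-1-yl]cyclohex-2-en-1-ol | C#C/C=C(C)/C=C/[C@H]1C(C)=C[C@H](O)CC1(C)C | intermediate
24 | ε-ring E-dienylzirconocene chloride from 23, zirconium on C12' and the 3'-oxygen bound to a second chlorozirconocene (formed in the flask; cyclopentadienyl rings drawn σ-bonded) | Cl[Zr](C2C=CC=C2)(C2C=CC=C2)/C=C/C=C(C)/C=C/[C@H]1C(C)=C[C@H](O[Zr](Cl)(C2C=CC=C2)C2C=CC=C2)CC1(C)C | intermediate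
25 | (3R,3'R,6'R)-lutein 3-O-tert-butyldimethylsilyl ether | CC(C)(C)[Si](C)(C)O[C@@H]1CC(C)=C(/C=C/C(C)=C/C=C/C(C)=C/C=C/C=C(C)/C=C/C=C(C)/C=C/[C@H]2C(C)=C[C@H](O)CC2(C)C)C(C)(C)C1 | intermediate
26 | (3R,3'R,6'R)-lutein, all-E β,ε-carotene-3,3'-diol | O[C@@H]1CC(C)=C(/C=C/C(C)=C/C=C/C(C)=C/C=C/C=C(C)/C=C/C=C(C)/C=C/[C@H]2C(C)=C[C@H](O)CC2(C)C)C(C)(C)C1 | intermediate
27 | α-linolenic acid, (9Z,12Z,15Z)-octadeca-9,12,15-trienoic acid | CC/C=C\C/C=C\C/C=C\CCCCCCCC(=O)O | starting material
28 | O-acylisourea of 27 with DCC (formed in the flask) | CC/C=C\C/C=C\C/C=C\CCCCCCCC(=O)OC(=NC1CCCCC1)NC1CCCCC1 | intermediate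
29 | lutein 3-mono-α-linolenate, ester on the β-ring (formed in the flask) | CC/C=C\C/C=C\C/C=C\CCCCCCCC(=O)O[C@@H]1CC(C)=C(/C=C/C(C)=C/C=C/C(C)=C/C=C/C=C(C)/C=C/C=C(C)/C=C/[C@H]2C(C)=C[C@H](O)CC2(C)C)C(C)(C)C1 | intermediate
30 | lutein 3'-mono-α-linolenate, ester on the ε-ring (formed in the flask) | O[C@@H]1CC(C)=C(/C=C/C(C)=C/C=C/C(C)=C/C=C/C=C(C)/C=C/C=C(C)/C=C/[C@H]2C(C)=C[C@H](OC(=O)CCCCCCC/C=C\C/C=C\C/C=C\CC)CC2(C)C)C(C)(C)C1 | intermediate
31 | (3R,3'R,6'R)-lutein di-α-linolenate | CC/C=C\C/C=C\C/C=C\CCCCCCCC(=O)O[C@@H]1CC(C)=C(/C=C/C(C)=C/C=C/C(C)=C/C=C/C=C(C)/C=C/C=C(C)/C=C/[C@H]2C(C)=C[C@H](OC(=O)CCCCCCC/C=C\C/C=C\C/C=C\CC)CC2(C)C)C(C)(C)C1 | target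

Total step count: 17. Longest linear sequence: 9 steps (steps 1, 2, 4, 5, 6, 9, 15, 16 and 17, from 1).

Steps most likely to fail

Step 15. Oxidative addition into the hindered, methyl-bearing C13'–Br bond may be slow, so that protonolysis or homocoupling of the dienylzirconocene and geometric scrambling of the polyene on prolonged warming overtake the cross-coupling. The fallback sets out from 23: palladium-catalysed hydrostannation (Bu3SnH, PdCl2(PPh3)2, THF) should give the isolable, purifiable ε-ring trienylstannane F1, and a Stille coupling of F1 with 16 (Pd2(dba)3, AsPh3, NMP, rt) forms the same C12'–C13' bond without zirconium or zinc and comes back to the route at 25.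

Step 9. The product may couple a second time at its remaining C–Br bond (over-reaction on a symmetric dielectrophile), giving a C40 bis-adduct and a difficult separation. The fallback is an unsymmetric, non-statistical assembly that sets out from 9 and 11: stannane 13 is made on purpose and isolated (11 with an excess of 12 under the conditions of step 8), the zirconocene 15 from 9 is coupled at the C–Br bond of 13 (Pd(PPh3)4, ZnCl2, THF), tin being inert under these conditions, to give the β-ring C21 trienylstannane F2, and a Stille coupling of F2 with 11 at its C–I bond comes back to the route at 16.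

Step 12. Hydride delivery to the ring enone may show poor facial selectivity if catalyst control and substrate bias oppose each other, giving the 3'-epimeric alcohol. The fallback sets out from 19: Luche reduction (NaBH4, CeCl3·7H2O, MeOH, −78 °C) and chromatography give the cis alcohol F3, a Mitsunobu reaction (4-nitrobenzoic acid, PPh3, DIAD, THF) inverts the carbinol to the trans 4-nitrobenzoate F4, and methanolysis (K2CO3, MeOH) comes back to the route at 20.

Further compounds
F1 | step 15 | ε-ring trienylstannane, (1R,4R)-3,5,5-trimethyl-4-[(1E,3E,5E)-3-methyl-6-(tributylstannyl)hexa-1,3,5-trien-1-yl]cyclohex-2-en-1-ol | CCCC[Sn](CCCC)(CCCC)/C=C/C=C(C)/C=C/[C@H]1C(C)=C[C@H](O)CC1(C)C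
F2 | step 9 | β-ring C21 trienylstannane, tin on C15' | CC(C)(C)[Si](C)(C)O[C@@H]1CC(C)=C(/C=C/C(C)=C/C=C/C(C)=C/C=C/[Sn](CCCC)(CCCC)CCCC)C(C)(C)C1
F3 | step 12 | cis alcohol, (2E,4E)-5-[(1R,4S)-4-hydroxy-2,6,6-trimethylcyclohex-2-en-1-yl]-3-methylpenta-2,4-dienenitrile | N#C/C=C(C)/C=C/[C@H]1C(C)=C[C@@H](O)CC1(C)C
F4 | step 12 | trans 4-nitrobenzoate, (1R,4R)-4-[(1E,3E)-4-cyano-3-methylbuta-1,3-dien-1-yl]-3,5,5-trimethylcyclohex-2-en-1-yl 4-nitrobenzoate | N#C/C=C(C)/C=C/[C@H]1C(C)=C[C@H](OC(=O)c2ccc(cc2)[N+](=O)[O-])CC1(C)C
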